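There are 4 questions on this flask, and I answer them with one quantity.

| setting | beta | delta | flask |
|---|---|---|---|
| Q | 0.10 M | 0.050 M | 0.10 M |
| X | 7.3 × 10⁻⁴ mol% | 7.3 × 10⁻⁴ mol% | 7.3 × 10⁻⁴ mol% |
| temperature | 25 °C | 10 °C | 25 °C |
| remark | the very flask that is asked about, followed so far | run made earlier |  |
| time |  |  | 4.0 d |

| run | time / h | E / % |
|---|---|---|
| beta | 15.0 | 23.0 |
| beta | 30.0 | 24.0 |
| beta | 40.0 | 25.5 |
| beta | 60.0 | 24.3 |
| delta | 2.00 | 3.0 |
| delta | 6.00 | 6.6 |
| delta | 10.0 | 10.2 |
| delta | 15.0 | 14.8 |

(each reading ± 0.5 percentage points)

1. E, in percent of the Q first charged, at 4.0 d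
2. the remedy with the largest gain of E, or "none" below 2 percentage points (Thursday's / Saturday's / Monday's / Friday's / none)
3. E present, with what was taken out counted in, in percent of the Q first charged, after Saturday's
4. E present, with what was taken out counted in, in percent of the Q first charged, after Friday's

- Thursday's: at 4.0 d take out 90 % of the E then present, then wait 30 h
- Saturday's: change nothing and wait 30 h more
- Monday's: at 4.0 d raise the temperature by 15 K, then wait 30 h
- Friday's: at 4.0 d add X, 50.0 % of the amount charged, then wait 30 h

- what is taken out of E is counted as made
- additions bring no volume worth counting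

Flask beta and the delta run look alike: same loading of X, E rising. Beta stands flat; its last 3 readings average 0.246 of the charge, each with a scatter of 0.5 percentage points. Delta, colder and with less Q, ends its readings at 14.8 %, still rising by 0.00908 h⁻¹. At that slope delta reaches the plateau level of beta at 27.1 h, later than its own last reading, so the readings of delta end below that level and show no stop.

A flat line can mean equilibrium, a dead X, or a loss of E that needs Q. The readings do not choose. I commit to the third.

Suppose X makes E at a rate proportional to Q, and E is lost at a rate proportional to E times Q. Q stands in both rates, so they balance at one level of E, c, whatever Q is. Dividing one rate by the other removes time, and taking Q down to zero gives the plateau p = c(1 − exp(−(1 + p)/(2c))). The exponential is the small correction. Starting from c = p, one pass gives 0.267 and a second gives 0.272. This ceiling, the fraction of the charge at which the loss of E equals its making, is a quasi-steady level. On this reckoning beta stops with Q at zero, so E stays at 0.246 and no remedy gains anything.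

The forecast gives 24.6 % now and 24.6 % after Saturday's, as I do, but parts from me with Friday's as best and 35.5 % after Friday's; its ground reads: “Fresh X at half the dose gives about half the original yield”.

    Q + X ⇌ G (K = 3.90 M⁻¹, k = 78000 M⁻¹ min⁻¹, Ea = 39.0 kJ mol⁻¹, ΔH = 0 kJ mol⁻¹)
    X → L (k = 1.80 × 10⁻⁵ min⁻¹, Ea = 195 kJ mol⁻¹)
    G → X + E (k = 640 min⁻¹, Ea = 59.0 kJ mol⁻¹)
    Q + E → D (k = 0.0580 M⁻¹ min⁻¹, Ea = 75.0 kJ mol⁻¹)
    (constants at 25 °C)

The flask gives 24.4 % now, none as best, and 24.4 % after Friday's. At 4.93 h E is made 1.44 times as fast as it is used up, and its half-life by Q + E → D is 3.6 h, shorter than the 4.0 d waited; at 96.0 h the limiting reagent Q stands at 0 %, with E 0.0280 below my ceiling. With 0.0029 mol% of X the ceiling scales to 1.08, two passes from 0.5 give 0.541 and 0.551, and that flask holds 55.2 % of E.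

Readings and results are simulated for an exercise; noise was put on by code.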